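**Strategy.** The target is read as a hidden 2,3-bis(4-hydroxybenzyl)succinate (C4–C3–C3'–C4') whose two carboxyls are aryl esters of phloroglucinol-type ring A and pentaoxygenated ring B. Everything rests on cutting the aryl–benzylic bonds C4a'–C4' and C4a–C4. The key step is a twofold oxidative C–H/C–H coupling: DDQ converts each p-hydroxybenzyl CH2 into a p-quinone methide (polarity reversal), which the ortho C–H of the neighbouring aryl ester captures, closing both lactone rings and setting C4 and C4'. It exploits the fact that ring B has one free carbon (C4a', ortho to O1'). The precursor is an acyclic mixed diaryl (2R,3R)-succinate; C3 and C3' are corrected afterwards by kinetic protonation.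

Key step: step 8

Remark: locants follow chroman-2-one numbering, unprimed for the 5,7-dioxygenated half (ring A) and primed for the 5',6',7',8'-tetraoxygenated half (ring B). The given structure is (3S,4R,3'S,4'R), that is 3,4-cis in both lactone rings. 1,2,3,4-Tetramethoxybenzene is taken as a purchasable starting material.

Step 1
Reactants: 1 3-[4-(benzyloxy)phenyl]propanoic acid; 2 (S)-4-benzyl-1,3-oxazolidin-2-one
Product: 4 (S)-4-benzyl-3-{3-[4-(benzyloxy)phenyl]propanoyl}-1,3-oxazolidin-2-one, via mixed pivalic anhydride 3 (not isolated)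
Conditions: PivCl, Et3N, THF, −20 °C; then 2, LiCl, −20 °C to rt
Reagents that add atoms: none
Why: N-acylation of the oxazolidinone through the mixed pivalic anhydride with LiCl activation, a standard way to attach this auxiliary; no stereocenter is formed.

Step 2
Reactants: 4 (S)-4-benzyl-3-{3-[4-(benzyloxy)phenyl]propanoyl}-1,3-oxazolidin-2-one (2 equiv; two molecules are joined at their α-carbons)
Product: 6 (4S,4'S)-3,3'-{(2R,3R)-2,3-bis[4-(benzyloxy)benzyl]butanedioyl}bis(4-benzyl-1,3-oxazolidin-2-one), via lithium Z-enolate 5 (not isolated)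
Conditions: LiN(i-Pr)2 (LDA, 1.1 equiv per 4), THF, −78 °C; then TiCl4 (1.1 equiv per 4), −78 to 0 °C
Reagents that add atoms: second molecule of acyl oxazolidinone 4, O=C(CCc1ccc(OCc2ccccc2)cc1)N1[C@@H](Cc2ccccc2)COC1=O
Why: oxidative enolate homocoupling, in which two molecules of the chelated Z-enolate 5 are each oxidised by one electron by tetravalent titanium and the α-radicals dimerise; each new bond forms on the enolate face opposite the auxiliary benzyl group, the same sense as in auxiliary-controlled alkylation, which should give the C2-symmetric (2R,3R) succinate.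

Step 3
Reactants: 6 (4S,4'S)-3,3'-{(2R,3R)-2,3-bis[4-(benzyloxy)benzyl]butanedioyl}bis(4-benzyl-1,3-oxazolidin-2-one)
Product: 8 (2R,3R)-2,3-bis[4-(benzyloxy)benzyl]butanedioic acid, via bis(peroxy acid) 7 (not isolated)
Conditions: LiOH, H2O2 (30%), THF/H2O, 0 °C; then Na2SO3 (aq.); then HCl (aq.)
Reagents that add atoms: hydrogen peroxide, OO
Why: hydroperoxide cleavage of the exocyclic imide carbonyls (LiOOH hydrolysis) proceeds without enolisation, so both α-stereocenters should be retained and auxiliary 2 is recovered.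

Step 4
Reactants: 9 1,2,3,4-tetramethoxybenzene
Product: 12 2,3,4,5-tetramethoxyphenol, via aryllithium 10 (not isolated), via dimethyl arylboronate 11 (not isolated)
Conditions: n-BuLi, TMEDA, THF, 0 °C; B(OMe)3, −78 °C to rt; then AcOH, H2O2 (30%), 0 °C to rt
Reagents that add atoms: hydrogen peroxide, OO
Why: directed ortho-lithiation next to a methoxy group (the two free positions are equivalent), borylation and oxidative carbon-to-oxygen migration give the phenol with its only ring C–H ortho to the hydroxyl; no stereocenter.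

Step 5
Reactants: 8 (2R,3R)-2,3-bis[4-(benzyloxy)benzyl]butanedioic acid; 12 2,3,4,5-tetramethoxyphenol
Product: 14 (2R,3R)-2,3-bis[4-(benzyloxy)benzyl]-4-oxo-4-(2,3,4,5-tetramethoxyphenoxy)butanoic acid, via cyclic anhydride 13 (not isolated)
Conditions: DCC (1.0 equiv), CH2Cl2, 0 °C to rt; then 12, DMAP (cat.), rt
Reagents that add atoms: none
Why: carbodiimide dehydration to the trans cyclic anhydride followed by DMAP-catalysed ring opening with the phenol; the two carbonyls of the C2-symmetric anhydride are homotopic, so a single monoester should form and the stereocenters are untouched.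

Step 6
Reactants: 14 (2R,3R)-2,3-bis[4-(benzyloxy)benzyl]-4-oxo-4-(2,3,4,5-tetramethoxyphenoxy)butanoic acid; 15 3,5-dimethoxyphenol
Product: 16 1-(3,5-dimethoxyphenyl) 4-(2,3,4,5-tetramethoxyphenyl) (2R,3R)-2,3-bis[4-(benzyloxy)benzyl]butanedioate
Conditions: EDC·HCl, DMAP (cat.), CH2Cl2, 0 °C to rt
Reagents that add atoms: none
Why: Steglich esterification; the free acid is activated by the carbodiimide faster than its carboxylate can displace the neighbouring electron-rich aryloxide, so the mixed diester should form without scrambling and without touching the stereocenters.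

Step 7
Reactants: 16 1-(3,5-dimethoxyphenyl) 4-(2,3,4,5-tetramethoxyphenyl) (2R,3R)-2,3-bis[4-(benzyloxy)benzyl]butanedioate
Product: 17 1-(3,5-dimethoxyphenyl) 4-(2,3,4,5-tetramethoxyphenyl) (2R,3R)-2,3-bis(4-hydroxybenzyl)butanedioate
Conditions: H2 (1 atm), Pd/C (10 wt% palladium on carbon), EtOAc, rt
Reagents that add atoms: none
Why: neutral hydrogenolysis of the two benzyl ethers frees the para-phenols needed for oxidation while aryl esters and methyl ethers are inert; no stereocenter is affected.

Step 8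
Reactants: 17 1-(3,5-dimethoxyphenyl) 4-(2,3,4,5-tetramethoxyphenyl) (2R,3R)-2,3-bis(4-hydroxybenzyl)butanedioate
Product: 19 (3R,4R,3'R,4'R)-4,4'-bis(4-hydroxyphenyl)-5,7,5',6',7',8'-hexamethoxy-3,3'-bichroman-2,2'-dione (3,4-trans in both rings), via bis(quinone methide) 18 (not isolated)
Conditions: DDQ (2.05 equiv), CH2Cl2/(CF3)2CHOH 10:1 (0.005 M), −20 to 0 °C
Reagents that add atoms: none
Why: DDQ abstracts hydride from each benzylic CH2 para to a free phenol to give p-quinone methide 18 (the two sites may react one after the other), and the ortho C–H carbon of the adjacent aryl ester (C4a of ring A, C4a' of ring B) adds to it in an intramolecular Friedel–Crafts 1,6-addition, after which the phenol rearomatises. The closest known reactions are the DDQ dehydrogenation of p-alkylphenols to quinone methides and the DDQ-mediated benzylic Friedel–Crafts cyclisation of dibenzylbutyrolactone lignans to aryltetralins. Each six-membered lactone closes in a 6-exo-trig mode with respect to the exocyclic C=C of the quinone methide (cyclialkylation of the ester arene). C4 and C4' are controlled by the neighbouring C3 and C3' centers: the peri methoxy group at C5 or C5' forces the 4-hydroxyphenyl group pseudoaxial and the bulky succinate substituent then sits anti to it, so the 3,4-trans isomer with 4R and 4'R should be favoured. The step needs chemoselective oxidation of the phenols (neutral DDQ leaves the methoxyarenes alone), regioselectivity (ring B offers only C4a'–H, ring A two equivalent ortho positions, six- beats seven-membered closure) and ring closure faster than tautomerisation to the cinnamate or over-oxidation; low temperature, high dilution, stoichiometric DDQ and hydrogen-bond activation by the fluorinated alcohol are meant to secure this.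

Step 9
Reactants: 19 (3R,4R,3'R,4'R)-4,4'-bis(4-hydroxyphenyl)-5,7,5',6',7',8'-hexamethoxy-3,3'-bichroman-2,2'-dione
Product: 21 (3S,4R,3'S,4'R)-4,4'-bis(4-hydroxyphenyl)-5,7,5',6',7',8'-hexamethoxy-3,3'-bichroman-2,2'-dione (3,4-cis in both rings), via tetralithium bis-enolate 20 (not isolated)
Conditions: LiN(i-Pr)2 (LDA, 4.5 equiv), THF, −78 to −40 °C; then AcOH (excess) in THF, −78 °C
Reagents that add atoms: none
Why: deprotonation of both phenols and both lactone α-carbons followed by kinetic protonation of the lactone enolates, which should deliver each proton to the face opposite the pseudoaxial C4 or C4' aryl group, so that H ends up trans to aryl and C3 and C3' are inverted to S (3,4-cis) while C4 and C4' stay untouched.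

Step 10
Reactants: 21 (3S,4R,3'S,4'R)-4,4'-bis(4-hydroxyphenyl)-5,7,5',6',7',8'-hexamethoxy-3,3'-bichroman-2,2'-dione
Product: 23 (3S,4R,3'S,4'R)-5,7,5',6',7',8'-hexahydroxy-4,4'-bis(4-hydroxyphenyl)-3,3'-bichroman-2,2'-dione (CNP0064734.1), via octakis(dibromoboryl) ether 22 (not isolated)
Conditions: BBr3 (12 equiv), CH2Cl2, −78 to 0 °C; then H2O, 0 °C, under argon
Reagents that add atoms: none
Why: Lewis-acid cleavage of the six aryl methyl ethers (bromide attack at methyl of the boron-complexed ether) under base-free conditions, in which the aryl lactones persist and the kinetically set cis centers at C3 and C3' should not enolise.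

**Compound list**

1 | 3-[4-(benzyloxy)phenyl]propanoic acid | OC(=O)CCc1ccc(OCc2ccccc2)cc1 | starting material
2 | (S)-4-benzyl-1,3-oxazolidin-2-one | O=C1N[C@@H](Cc2ccccc2)CO1 | starting material
3 | 3-[4-(benzyloxy)phenyl]propanoic pivalic anhydride | CC(C)(C)C(=O)OC(=O)CCc1ccc(OCc2ccccc2)cc1 | intermediate
4 | (S)-4-benzyl-3-{3-[4-(benzyloxy)phenyl]propanoyl}-1,3-oxazolidin-2-one | O=C(CCc1ccc(OCc2ccccc2)cc1)N1[C@@H](Cc2ccccc2)COC1=O | intermediate
5 | lithium Z-enolate of 4 | [Li+].[O-]/C(=C\Cc1ccc(OCc2ccccc2)cc1)N1[C@@H](Cc2ccccc2)COC1=O | intermediate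
6 | (4S,4'S)-3,3'-{(2R,3R)-2,3-bis[4-(benzyloxy)benzyl]butanedioyl}bis(4-benzyl-1,3-oxazolidin-2-one) | O=C([C@H](Cc1ccc(OCc2ccccc2)cc1)[C@@H](Cc1ccc(OCc2ccccc2)cc1)C(=O)N1[C@@H](Cc2ccccc2)COC1=O)N1[C@@H](Cc2ccccc2)COC1=O | intermediate
7 | (2R,3R)-2,3-bis[4-(benzyloxy)benzyl]butanediperoxoic acid (formed as its lithium salt) | OOC(=O)[C@H](Cc1ccc(OCc2ccccc2)cc1)[C@@H](Cc1ccc(OCc2ccccc2)cc1)C(=O)OO | intermediate
8 | (2R,3R)-2,3-bis[4-(benzyloxy)benzyl]butanedioic acid | OC(=O)[C@H](Cc1ccc(OCc2ccccc2)cc1)[C@@H](Cc1ccc(OCc2ccccc2)cc1)C(=O)O | intermediate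
9 | 1,2,3,4-tetramethoxybenzene | COc1ccc(OC)c(OC)c1OC | starting material
10 | (2,3,4,5-tetramethoxyphenyl)lithium | [Li]c1cc(OC)c(OC)c(OC)c1OC | intermediate
11 | dimethyl (2,3,4,5-tetramethoxyphenyl)boronate | COB(OC)c1cc(OC)c(OC)c(OC)c1OC | intermediate
12 | 2,3,4,5-tetramethoxyphenol | Oc1cc(OC)c(OC)c(OC)c1OC | intermediate
13 | (3R,4R)-3,4-bis[4-(benzyloxy)benzyl]oxolane-2,5-dione | O=C1OC(=O)[C@H](Cc2ccc(OCc3ccccc3)cc2)[C@H]1Cc1ccc(OCc2ccccc2)cc1 | intermediate
14 | (2R,3R)-2,3-bis[4-(benzyloxy)benzyl]-4-oxo-4-(2,3,4,5-tetramethoxyphenoxy)butanoic acid | OC(=O)[C@H](Cc1ccc(OCc2ccccc2)cc1)[C@@H](Cc1ccc(OCc2ccccc2)cc1)C(=O)Oc1cc(OC)c(OC)c(OC)c1OC | intermediate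
15 | 3,5-dimethoxyphenol | COc1cc(O)cc(OC)c1 | starting material
16 | 1-(3,5-dimethoxyphenyl) 4-(2,3,4,5-tetramethoxyphenyl) (2R,3R)-2,3-bis[4-(benzyloxy)benzyl]butanedioate | COc1cc(OC)cc(OC(=O)[C@H](Cc2ccc(OCc3ccccc3)cc2)[C@@H](Cc2ccc(OCc3ccccc3)cc2)C(=O)Oc2cc(OC)c(OC)c(OC)c2OC)c1 | intermediate
17 | 1-(3,5-dimethoxyphenyl) 4-(2,3,4,5-tetramethoxyphenyl) (2R,3R)-2,3-bis(4-hydroxybenzyl)butanedioate | COc1cc(OC)cc(OC(=O)[C@H](Cc2ccc(O)cc2)[C@@H](Cc2ccc(O)cc2)C(=O)Oc2cc(OC)c(OC)c(OC)c2OC)c1 | intermediate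
18 | bis(p-quinone methide) of 17 (each ArCH2 turned into a (4-oxocyclohexa-2,5-dien-1-ylidene)methyl group; succinate carbons as in 17) | COc1cc(OC)cc(OC(=O)[C@H](C=C2C=CC(=O)C=C2)[C@@H](C=C2C=CC(=O)C=C2)C(=O)Oc2cc(OC)c(OC)c(OC)c2OC)c1 | intermediate
19 | (3R,4R,3'R,4'R)-4,4'-bis(4-hydroxyphenyl)-5,7,5',6',7',8'-hexamethoxy-3,3'-bichroman-2,2'-dione | O=C1Oc2cc(OC)cc(OC)c2[C@@H](c2ccc(O)cc2)[C@@H]1[C@@H]1C(=O)Oc2c(OC)c(OC)c(OC)c(OC)c2[C@H]1c1ccc(O)cc1 | intermediate
20 | tetralithium bis(phenoxide) bis(enolate) of 19 | [Li+].[Li+].[Li+].[Li+].[O-]C1=C(C2=C([O-])Oc3c(OC)c(OC)c(OC)c(OC)c3[C@H]2c2ccc([O-])cc2)[C@H](c2ccc([O-])cc2)c2c(OC)cc(OC)cc2O1 | intermediate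
21 | (3S,4R,3'S,4'R)-4,4'-bis(4-hydroxyphenyl)-5,7,5',6',7',8'-hexamethoxy-3,3'-bichroman-2,2'-dione | O=C1Oc2cc(OC)cc(OC)c2[C@@H](c2ccc(O)cc2)[C@H]1[C@H]1C(=O)Oc2c(OC)c(OC)c(OC)c(OC)c2[C@H]1c1ccc(O)cc1 | intermediate
22 | octakis(dibromoboryl) ether of the target (idealised form of the boron aryloxides before hydrolysis) | O=C1Oc2cc(OB(Br)Br)cc(OB(Br)Br)c2[C@@H](c2ccc(OB(Br)Br)cc2)[C@H]1[C@H]1C(=O)Oc2c(OB(Br)Br)c(OB(Br)Br)c(OB(Br)Br)c(OB(Br)Br)c2[C@H]1c1ccc(OB(Br)Br)cc1 | intermediate
23 | (3S,4R,3'S,4'R)-5,7,5',6',7',8'-hexahydroxy-4,4'-bis(4-hydroxyphenyl)-3,3'-bichroman-2,2'-dione | O=C1Oc2cc(O)cc(O)c2[C@@H](c2ccc(O)cc2)[C@H]1[C@H]1C(=O)Oc2c(O)c(O)c(O)c(O)c2[C@H]1c1ccc(O)cc1 | target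

**Step count.** Total: 10 steps. Longest linear sequence: 9 steps (steps 1, 2, 3, 5, 6, 7, 8, 9, 10); step 4 is a one-step side branch.

**Steps most likely to fail**

Step 8. The quinone methide may tautomerise to the 4-hydroxycinnamate before the arene adds, which would erase the C3 or C3' controller. The product may be oxidised further at its diarylmethine C–H toward the 4-arylcoumarin. The arene may also add with poor facial selectivity. Fallback: oxidation and C–C bond formation are separated. From 17, DDQ in MeOH/CH2Cl2 at 0 °C should trap both quinone methides with the solvent and give the bis(benzylic methyl ether) F1. After removal of the spent oxidant, F1 is ionised with BF3·OEt2 in CH2Cl2 at −78 °C. The p-hydroxybenzyl cations then close both lactones by the same Friedel–Crafts ring closure with no oxidant present and at a temperature that favours the anti approach, and the route is rejoined at 19.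

Step 9. The pseudoequatorial C3–H and C3'–H of the trans lactones may be removed slowly. The aryl ester enolates may open to ketenes on warming. The quench may protonate with incomplete facial selectivity. Fallback: the polyanion is not quenched directly. From 19, LiN(i-Pr)2 with Me3SiCl as internal quench (THF, −78 °C) should give the tetrakis(trimethylsilyl) bis(ketene acetal) F2. This neutral compound is then protonated under reagent control with the Lewis-acid-assisted Brønsted acid (R)-BINOL·SnCl4 in toluene at −78 °C, the BINOL enantiomer being exchanged for its antipode if it proves mismatched with the substrate bias. Mild acidic work-up removes the aryl silyl ethers, and the route is rejoined at 21.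

Step 10. The kinetically set cis centers may epimerise under the Lewis and Brønsted acid, and the electron-rich tetrahydroxy ring may be oxidised by air during work-up. Fallback: the order of events is changed so that the last step is a neutral desilylation. From 19, BBr3 demethylation is carried out on the configurationally robust trans,trans compound to give the octaphenol F3. Persilylation with Et3SiCl and imidazole gives the octakis(triethylsilyl) ether F4. Kinetic protonation as in step 9 (LiN(i-Pr)2, 2.2 equiv; AcOH, −78 °C) gives the cis,cis octakis(triethylsilyl) ether F5. HF·pyridine in THF at 0 °C then releases the target 23.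

**Further compounds**

F1 | step 8 | 1-(3,5-dimethoxyphenyl) 4-(2,3,4,5-tetramethoxyphenyl) 2,3-bis[(4-hydroxyphenyl)(methoxy)methyl]butanedioate (succinate carbons configured as in 17, methoxy-bearing carbons as a mixture) | COc1cc(OC)cc(OC(=O)[C@H](C(OC)c2ccc(O)cc2)[C@@H](C(OC)c2ccc(O)cc2)C(=O)Oc2cc(OC)c(OC)c(OC)c2OC)c1
F2 | step 9 | tetrakis(trimethylsilyl) bis(ketene acetal) of 19 (both phenols and both lactone enols silylated; 4R,4'R) | C[Si](C)(C)OC1=C(C2=C(O[Si](C)(C)C)Oc3c(OC)c(OC)c(OC)c(OC)c3[C@H]2c2ccc(O[Si](C)(C)C)cc2)[C@H](c2ccc(O[Si](C)(C)C)cc2)c2c(OC)cc(OC)cc2O1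
F3 | step 10 | (3R,4R,3'R,4'R)-5,7,5',6',7',8'-hexahydroxy-4,4'-bis(4-hydroxyphenyl)-3,3'-bichroman-2,2'-dione | O=C1Oc2cc(O)cc(O)c2[C@@H](c2ccc(O)cc2)[C@@H]1[C@@H]1C(=O)Oc2c(O)c(O)c(O)c(O)c2[C@H]1c1ccc(O)cc1
F4 | step 10 | octakis(triethylsilyl) ether of F3 (3R,4R,3'R,4'R) | O=C1Oc2cc(O[Si](CC)(CC)CC)cc(O[Si](CC)(CC)CC)c2[C@@H](c2ccc(O[Si](CC)(CC)CC)cc2)[C@@H]1[C@@H]1C(=O)Oc2c(O[Si](CC)(CC)CC)c(O[Si](CC)(CC)CC)c(O[Si](CC)(CC)CC)c(O[Si](CC)(CC)CC)c2[C@H]1c1ccc(O[Si](CC)(CC)CC)cc1
F5 | step 10 | octakis(triethylsilyl) ether of the target (3S,4R,3'S,4'R) | O=C1Oc2cc(O[Si](CC)(CC)CC)cc(O[Si](CC)(CC)CC)c2[C@@H](c2ccc(O[Si](CC)(CC)CC)cc2)[C@H]1[C@H]1C(=O)Oc2c(O[Si](CC)(CC)CC)c(O[Si](CC)(CC)CC)c(O[Si](CC)(CC)CC)c(O[Si](CC)(CC)CC)c2[C@H]1c1ccc(O[Si](CC)(CC)CC)cc1
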